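**Plan**

- Locants: unprimed for the inner dihydrobenzofuran (its benzene ring is ring A, which carries the styryl group), primed for the outer one (its benzene ring is ring M). Retrosynthetically the nine phenols become methyl ethers and the styryl C=C is cut (Horner–Wadsworth–Emmons), leaving an ester at C6.
- Ring A is then taken back to a saturated ring. Its C3a lies between the two oxygen-bearing carbons C4 and C7a, which is the 2-position of a cyclohexane-1,3-dione, and C2 carries the oxygen-rich ring M. Cutting C3–C3a and O1–C2 therefore gives methyl 3,5-dioxocyclohexane-1-carboxylate and a stilbene.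
- The stilbene is cut at C7' (Heck) to a 7'-bromo outer dihydrobenzofuran. Its C2'–C3' bond is cut to a diaryl carbene and the benzylic C–H bond of a 2,4-dimethoxybenzyl ether.
- Forward order: outer dihydrofuran ring (steps 1–7), stilbene (8), inner dihydrofuran ring by oxidative (3+2) annulation (10), aromatisation of ring A (11), styryl arm (12–14), demethylation (15).
- Stereochemistry: C3' comes from the chiral dirhodium carboxylate in the C–H insertion, and C2' from acid equilibration to trans. C2/C3 are set trans by the cation closure of the annulation; their sense relative to C2'/C3' is not controlled and is obtained by separating the two trans diastereomers.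

Key step: step 10

Assumption: Rh2(S-PTAD)4 (dirhodium tetrakis[(S)-(1-adamantyl)(N-phthalimido)acetate]) is taken to give the (2R,3S) cis product 10; if the induction runs the other way, Rh2(R-PTAD)4 is used in the same way.

**Step 1**
Reactants: 1 2-bromo-5-methoxyphenol
Product: 2 3-bromo-2-hydroxy-6-methoxybenzaldehyde
Conditions: MgCl2, Et3N, (CH2O)n, MeCN, reflux; aq. HCl
Reagents that add atoms: paraformaldehyde (formaldehyde), C=O
Why: Magnesium-phenoxide-directed ortho-formylation (Casnati–Skattebøl reaction) can only strike C6, the single free ortho position, because the other one carries bromine; a second formaldehyde takes up the hydride and leaves as methanol.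

**Step 2**
Reactants: 2 3-bromo-2-hydroxy-6-methoxybenzaldehyde; 3 2,4-dimethoxybenzyl alcohol
Product: 4 3-bromo-2-[(2,4-dimethoxyphenyl)methoxy]-6-methoxybenzaldehyde
Conditions: PPh3, DIAD, THF, 0 °C → rt
Reagents that add atoms: none
Why: Mitsunobu etherification of the acidic salicylaldehyde phenol with a primary benzylic alcohol avoids the unstable 2,4-dimethoxybenzyl halide and installs the CH2 group that becomes C2'.

**Step 3**
Reactants: 4 3-bromo-2-[(2,4-dimethoxyphenyl)methoxy]-6-methoxybenzaldehyde; 5 3,5-dimethoxyphenylmagnesium chloride (THF solution)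
Product: 6 rac-{3-bromo-2-[(2,4-dimethoxyphenyl)methoxy]-6-methoxyphenyl}(3,5-dimethoxyphenyl)methanol
Conditions: THF, −20 → 0 °C; sat. aq. NH4Cl
Reagents that add atoms: none
Why: Grignard 1,2-addition to the aldehyde is far faster than magnesium–bromine exchange at the aryl bromide at this temperature, and the racemic carbinol centre is removed in step 4.

**Step 4**
Reactants: 6 rac-{3-bromo-2-[(2,4-dimethoxyphenyl)methoxy]-6-methoxyphenyl}(3,5-dimethoxyphenyl)methanol
Product: 7 {3-bromo-2-[(2,4-dimethoxyphenyl)methoxy]-6-methoxyphenyl}(3,5-dimethoxyphenyl)methanone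
Conditions: Dess–Martin periodinane, NaHCO3, CH2Cl2, rt
Reagents that add atoms: none
Why: Dess–Martin oxidation of a secondary diaryl carbinol under buffered conditions leaves the acid-sensitive 2,4-dimethoxybenzyl ether untouched.

**Step 5**
Reactants: 7 {3-bromo-2-[(2,4-dimethoxyphenyl)methoxy]-6-methoxyphenyl}(3,5-dimethoxyphenyl)methanone
Product: 8 hydrazone of 7, [{3-bromo-2-[(2,4-dimethoxyphenyl)methoxy]-6-methoxyphenyl}(3,5-dimethoxyphenyl)methylidene]hydrazine (E/Z mixture)
Conditions: N2H4·H2O (large excess), AcOH (cat.), n-BuOH, 110 °C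
Reagents that add atoms: hydrazine hydrate, NN.O
Why: Hydrazone formation at the diaryl ketone is driven by heat and excess hydrazine because the carbonyl is flanked by two ortho substituents, and the excess also suppresses azine formation.

**Step 6**
Reactants: 8 hydrazone of 7
Product: 10 (2R,3S)-7-bromo-2-(2,4-dimethoxyphenyl)-3-(3,5-dimethoxyphenyl)-4-methoxy-2,3-dihydro-1-benzofuran (cis), via diazo compound 9 (not isolated)
Conditions: MnO2, CH2Cl2, 0 °C; filter; Rh2(S-PTAD)4 (1 mol%), MeCN–CH2Cl2, −20 → 0 °C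
Reagents that add atoms: none
Why: MnO2 dehydrogenates the hydrazone to the diaryldiazomethane, whose donor/donor dirhodium carbene inserts into the activated 2,4-dimethoxybenzylic C–H bond five atoms away (enantioselective intramolecular 1,5 C–H insertion); the chiral carboxylate ligands fix C3' as S and the insertion delivers C2' cis to it.

**Step 7**
Reactants: 10 (2R,3S)-7-bromo-2-(2,4-dimethoxyphenyl)-3-(3,5-dimethoxyphenyl)-4-methoxy-2,3-dihydro-1-benzofuran
Product: 11 (2S,3S)-7-bromo-2-(2,4-dimethoxyphenyl)-3-(3,5-dimethoxyphenyl)-4-methoxy-2,3-dihydro-1-benzofuran (trans)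
Conditions: TFA, CH2Cl2, 0 °C
Reagents that add atoms: none
Why: Acid ionises the C2'–O1' bond to a 2,4-dimethoxybenzylic cation that recloses on the same oxygen to the thermodynamically preferred trans isomer (SN1 epimerisation at C2'), while C3' has no ionisable bond and keeps its configuration.

**Step 8**
Reactants: 11 (2S,3S)-7-bromo-2-(2,4-dimethoxyphenyl)-3-(3,5-dimethoxyphenyl)-4-methoxy-2,3-dihydro-1-benzofuran; 12 3,5-dimethoxystyrene
Product: 13 (2S,3S)-2-(2,4-dimethoxyphenyl)-3-(3,5-dimethoxyphenyl)-7-[(E)-2-(3,5-dimethoxyphenyl)ethenyl]-4-methoxy-2,3-dihydro-1-benzofuran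
Conditions: Pd2(dba)3 (cat.), P(t-Bu)3·HBF4 (cat.), Cy2NMe, dioxane, 80 °C
Reagents that add atoms: none
Why: Mizoroki–Heck coupling of the electron-rich ortho-alkoxy aryl bromide is enabled by the bulky, electron-rich phosphine, and syn insertion followed by syn β-hydride elimination gives the E stilbene.

**Step 9**
Reactants: 14 methyl 3,5-dihydroxybenzoate
Product: 15 methyl 3,5-dioxocyclohexane-1-carboxylate
Conditions: H2 (4 atm), Rh/Al2O3 (5 wt% Rh), NaOMe (1 equiv), MeOH, rt; then aq. HCl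
Reagents that add atoms: none
Why: Partial hydrogenation of a resorcinol as its monoanion stops at the stabilised 1,3-dione enolate (the classical dihydroresorcinol preparation), and methoxide in methanol cannot saponify the methyl ester.

**Step 10**
Reactants: 13 (2S,3S)-2-(2,4-dimethoxyphenyl)-3-(3,5-dimethoxyphenyl)-7-[(E)-2-(3,5-dimethoxyphenyl)ethenyl]-4-methoxy-2,3-dihydro-1-benzofuran; 15 methyl 3,5-dioxocyclohexane-1-carboxylate
Product: 16 methyl (2S,3S)-2-[(2S,3S)-2-(2,4-dimethoxyphenyl)-3-(3,5-dimethoxyphenyl)-4-methoxy-2,3-dihydro-1-benzofuran-7-yl]-3-(3,5-dimethoxyphenyl)-4-oxo-2,3,4,5,6,7-hexahydro-1-benzofuran-6-carboxylate (both C6 epimers)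
Conditions: 15 (2 equiv), Mn(OAc)3·2H2O (2.5 equiv), Cu(OAc)2·H2O (0.2 equiv), AcOH–MeCN (3:1), 40 °C, Ar
Reagents that add atoms: none
Why: Mn(OAc)3 binds the enol of 15 and oxidises it by inner-sphere electron transfer to the electrophilic radical at the dione 2-position (the future C3a), which adds to the stilbene carbon carrying the 3,5-dimethoxyphenyl ring and so forms C3–C3a. The adduct radical, benzylic to ring M, is oxidised by divalent copper (regenerated by trivalent manganese) to a cation stabilised by the ortho ring oxygen O1' and the para methoxy group at C4', and the enol oxygen captures it in a 5-exo-trig closure that forms O1–C2 and the inner dihydrofuran ring. The closest known reaction type is the Mn(OAc)3-mediated oxidative (3+2) annulation of cyclic 1,3-diones with aryl alkenes to 2,3-dihydrofurans. C2 and C3 are set trans because the cation closes with the two aryl groups on opposite faces of the new ring, the arrangement that is also thermodynamically preferred. The alkene face relative to C2'/C3' is not controlled, so 16 should form together with its inner-ring (2R,3R) trans diastereomer; the mixture is carried into step 11 and separated there. The step needs regioselectivity between the two alkene carbons, secured by the much better cation-stabilising ring M against the meta-dimethoxy ring, and chemoselectivity for the dione over the methoxyarenes, secured because only the enolisable dione binds manganese.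

**Step 11**
Reactants: 16 methyl (2S,3S)-2-[…-7-yl]-3-(3,5-dimethoxyphenyl)-4-oxo-2,3,4,5,6,7-hexahydro-1-benzofuran-6-carboxylate (mixture from step 10)
Product: 17 methyl (2S,3S)-2-[(2S,3S)-2-(2,4-dimethoxyphenyl)-3-(3,5-dimethoxyphenyl)-4-methoxy-2,3-dihydro-1-benzofuran-7-yl]-3-(3,5-dimethoxyphenyl)-4-methoxy-2,3-dihydro-1-benzofuran-6-carboxylate
Conditions: I2 (2.2 equiv), MeOH, 65 °C; chromatographic separation of the two diastereomers
Reagents that add atoms: methanol, CO
Why: Iodine–methanol aromatisation of the dione-derived vinylogous ester (α-iodination, loss of HI and enol-ether formation) turns the enone into the C4 methyl ether of ring A and removes the C6 stereocentre, so that only two diastereomers remain, from which 17 is isolated.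

**Step 12**
Reactants: 17 methyl (2S,3S)-2-[…-7-yl]-3-(3,5-dimethoxyphenyl)-4-methoxy-2,3-dihydro-1-benzofuran-6-carboxylate
Product: 18 {(2S,3S)-2-[(2S,3S)-2-(2,4-dimethoxyphenyl)-3-(3,5-dimethoxyphenyl)-4-methoxy-2,3-dihydro-1-benzofuran-7-yl]-3-(3,5-dimethoxyphenyl)-4-methoxy-2,3-dihydro-1-benzofuran-6-yl}methanol
Conditions: i-Bu2AlH, CH2Cl2, −78 → 0 °C; aq. potassium sodium tartrate
Reagents that add atoms: none
Why: Hydride reduction of the aromatic methyl ester to the benzylic alcohol touches neither the aryl ethers nor the four stereocentres.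

**Step 13**
Reactants: 18 {…-2,3-dihydro-1-benzofuran-6-yl}methanol
Product: 19 (2S,3S)-2-[(2S,3S)-2-(2,4-dimethoxyphenyl)-3-(3,5-dimethoxyphenyl)-4-methoxy-2,3-dihydro-1-benzofuran-7-yl]-3-(3,5-dimethoxyphenyl)-4-methoxy-2,3-dihydro-1-benzofuran-6-carbaldehyde
Conditions: MnO2, CH2Cl2, rt
Reagents that add atoms: none
Why: MnO2 oxidises the benzylic alcohol selectively to the aldehyde without over-oxidation.

**Step 14**
Reactants: 19 (2S,3S)-…-2,3-dihydro-1-benzofuran-6-carbaldehyde; 20 diethyl (4-methoxybenzyl)phosphonate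
Product: 21 nona-O-methylgnetumontanin B, (2S,3S)-2-[(2S,3S)-2-(2,4-dimethoxyphenyl)-3-(3,5-dimethoxyphenyl)-4-methoxy-2,3-dihydro-1-benzofuran-7-yl]-3-(3,5-dimethoxyphenyl)-4-methoxy-6-[(E)-2-(4-methoxyphenyl)ethenyl]-2,3-dihydro-1-benzofuran
Conditions: KOt-Bu, THF, 0 °C → rt
Reagents that add atoms: none
Why: Horner–Wadsworth–Emmons olefination with the benzylic phosphonate anion gives the E stilbene through the favoured anti oxaphosphetane.

**Step 15**
Reactants: 21 nona-O-methylgnetumontanin B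
Product: 22 gnetumontanin B, (2S,3S,2'S,3'S)
Conditions: BBr3 (excess), CH2Cl2, −78 → 0 °C; MeOH, then aq. NaHCO3
Reagents that add atoms: none
Why: BBr3 cleaves the nine aryl methyl ethers by coordination at oxygen and bromide attack at methyl (Lewis-acid ether cleavage), and the low temperature is chosen to keep the two benzylic ring C–O bonds closed so that the four stereocentres are retained.

**Compound list**

1 | 2-bromo-5-methoxyphenol | COc1ccc(Br)c(O)c1 | starting material
2 | 3-bromo-2-hydroxy-6-methoxybenzaldehyde | COc1ccc(Br)c(O)c1C=O | intermediate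
3 | 2,4-dimethoxybenzyl alcohol | COc1ccc(CO)c(OC)c1 | starting material
4 | 3-bromo-2-[(2,4-dimethoxyphenyl)methoxy]-6-methoxybenzaldehyde | COc1ccc(COc2c(Br)ccc(OC)c2C=O)c(OC)c1 | intermediate
5 | 3,5-dimethoxyphenylmagnesium chloride | COc1cc(OC)cc([Mg]Cl)c1 | starting material
6 | rac-{3-bromo-2-[(2,4-dimethoxyphenyl)methoxy]-6-methoxyphenyl}(3,5-dimethoxyphenyl)methanol | COc1ccc(COc2c(Br)ccc(OC)c2C(O)c2cc(OC)cc(OC)c2)c(OC)c1 | intermediate
7 | {3-bromo-2-[(2,4-dimethoxyphenyl)methoxy]-6-methoxyphenyl}(3,5-dimethoxyphenyl)methanone | COc1ccc(COc2c(Br)ccc(OC)c2C(=O)c2cc(OC)cc(OC)c2)c(OC)c1 | intermediate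
8 | hydrazone of 7 (E/Z mixture) | COc1ccc(COc2c(Br)ccc(OC)c2C(=NN)c2cc(OC)cc(OC)c2)c(OC)c1 | intermediate
9 | 1-bromo-3-[diazo(3,5-dimethoxyphenyl)methyl]-2-[(2,4-dimethoxyphenyl)methoxy]-4-methoxybenzene (not isolated) | COc1ccc(COc2c(Br)ccc(OC)c2C(=[N+]=[N-])c2cc(OC)cc(OC)c2)c(OC)c1 | intermediate
10 | (2R,3S)-7-bromo-2-(2,4-dimethoxyphenyl)-3-(3,5-dimethoxyphenyl)-4-methoxy-2,3-dihydro-1-benzofuran (cis) | Brc1ccc(OC)c2c1O[C@@H](c1ccc(OC)cc1OC)[C@H]2c1cc(OC)cc(OC)c1 | intermediate
11 | (2S,3S)-7-bromo-2-(2,4-dimethoxyphenyl)-3-(3,5-dimethoxyphenyl)-4-methoxy-2,3-dihydro-1-benzofuran (trans) | Brc1ccc(OC)c2c1O[C@H](c1ccc(OC)cc1OC)[C@H]2c1cc(OC)cc(OC)c1 | intermediate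
12 | 3,5-dimethoxystyrene | C=Cc1cc(OC)cc(OC)c1 | starting material
13 | (2S,3S)-2-(2,4-dimethoxyphenyl)-3-(3,5-dimethoxyphenyl)-7-[(E)-2-(3,5-dimethoxyphenyl)ethenyl]-4-methoxy-2,3-dihydro-1-benzofuran | COc1cc(/C=C/c2ccc(OC)c3c2O[C@H](c2ccc(OC)cc2OC)[C@H]3c2cc(OC)cc(OC)c2)cc(OC)c1 | intermediate
14 | methyl 3,5-dihydroxybenzoate | COC(=O)c1cc(O)cc(O)c1 | starting material
15 | methyl 3,5-dioxocyclohexane-1-carboxylate | COC(=O)C1CC(=O)CC(=O)C1 | intermediate
16 | methyl (2S,3S)-2-[(2S,3S)-2-(2,4-dimethoxyphenyl)-3-(3,5-dimethoxyphenyl)-4-methoxy-2,3-dihydro-1-benzofuran-7-yl]-3-(3,5-dimethoxyphenyl)-4-oxo-2,3,4,5,6,7-hexahydro-1-benzofuran-6-carboxylate (both C6 epimers) | COC(=O)C1CC(=O)C2=C(C1)O[C@H](c1ccc(OC)c3c1O[C@H](c1ccc(OC)cc1OC)[C@H]3c1cc(OC)cc(OC)c1)[C@H]2c1cc(OC)cc(OC)c1 | intermediate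
17 | methyl (2S,3S)-2-[(2S,3S)-2-(2,4-dimethoxyphenyl)-3-(3,5-dimethoxyphenyl)-4-methoxy-2,3-dihydro-1-benzofuran-7-yl]-3-(3,5-dimethoxyphenyl)-4-methoxy-2,3-dihydro-1-benzofuran-6-carboxylate | COC(=O)c1cc(OC)c2c(c1)O[C@H](c1ccc(OC)c3c1O[C@H](c1ccc(OC)cc1OC)[C@H]3c1cc(OC)cc(OC)c1)[C@H]2c1cc(OC)cc(OC)c1 | intermediate
18 | {(2S,3S)-2-[(2S,3S)-2-(2,4-dimethoxyphenyl)-3-(3,5-dimethoxyphenyl)-4-methoxy-2,3-dihydro-1-benzofuran-7-yl]-3-(3,5-dimethoxyphenyl)-4-methoxy-2,3-dihydro-1-benzofuran-6-yl}methanol | OCc1cc(OC)c2c(c1)O[C@H](c1ccc(OC)c3c1O[C@H](c1ccc(OC)cc1OC)[C@H]3c1cc(OC)cc(OC)c1)[C@H]2c1cc(OC)cc(OC)c1 | intermediate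
19 | (2S,3S)-2-[(2S,3S)-2-(2,4-dimethoxyphenyl)-3-(3,5-dimethoxyphenyl)-4-methoxy-2,3-dihydro-1-benzofuran-7-yl]-3-(3,5-dimethoxyphenyl)-4-methoxy-2,3-dihydro-1-benzofuran-6-carbaldehyde | O=Cc1cc(OC)c2c(c1)O[C@H](c1ccc(OC)c3c1O[C@H](c1ccc(OC)cc1OC)[C@H]3c1cc(OC)cc(OC)c1)[C@H]2c1cc(OC)cc(OC)c1 | intermediate
20 | diethyl (4-methoxybenzyl)phosphonate | CCOP(=O)(Cc1ccc(OC)cc1)OCC | starting material
21 | nona-O-methylgnetumontanin B | COc1ccc(/C=C/c2cc(OC)c3c(c2)O[C@H](c2ccc(OC)c4c2O[C@H](c2ccc(OC)cc2OC)[C@H]4c2cc(OC)cc(OC)c2)[C@H]3c2cc(OC)cc(OC)c2)cc1 | intermediate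
22 | gnetumontanin B, (2S,3S,2'S,3'S) | Oc1ccc(/C=C/c2cc(O)c3c(c2)O[C@H](c2ccc(O)c4c2O[C@H](c2ccc(O)cc2O)[C@H]4c2cc(O)cc(O)c2)[C@H]3c2cc(O)cc(O)c2)cc1 | target

**Step count and risks**

Total step count: 15. Longest linear sequence: 14 steps (steps 1–8 and 10–15, from 2-bromo-5-methoxyphenol); step 9 is a one-step side branch.

**Step 6.** The diazo compound comes from a hydrazone whose carbon is flanked by two ortho substituents. Condensation (step 5) and dehydrogenation may therefore stall or divert to the azine, and the crowded carbene may insert with poor enantio- or cis-selectivity.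

The fallback sets out from ketone 7 and returns at 11, by-passing steps 5–7:
- Corey–Chaykovsky methylenation of 7 (Me3S+ I−, n-BuLi, THF) would give 2-{3-bromo-2-[(2,4-dimethoxyphenyl)methoxy]-6-methoxyphenyl}-2-(3,5-dimethoxyphenyl)oxirane F1.
- ZnI2-catalysed Meinwald rearrangement would convert it into 2-{3-bromo-2-[(2,4-dimethoxyphenyl)methoxy]-6-methoxyphenyl}-2-(3,5-dimethoxyphenyl)acetaldehyde F2.
- Addition of 2,4-dimethoxyphenylmagnesium bromide would give 2-{3-bromo-2-[(2,4-dimethoxyphenyl)methoxy]-6-methoxyphenyl}-1-(2,4-dimethoxyphenyl)-2-(3,5-dimethoxyphenyl)ethan-1-ol F3, as a diastereomer mixture that is of no consequence.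
- TFA with pentamethylbenzene in CH2Cl2 would cleave the 2,4-dimethoxybenzyl ether and ionise the carbinol. The freed phenol would close to the racemic trans dihydrobenzofuran, that is 11 together with its enantiomer (2R,3R)-7-bromo-2-(2,4-dimethoxyphenyl)-3-(3,5-dimethoxyphenyl)-4-methoxy-2,3-dihydro-1-benzofuran F4.
- Preparative chromatography on a chiral stationary phase would then deliver 11.

**Step 10.** Trivalent manganese may oxidise the electron-rich stilbene or the methoxyarenes by outer-sphere electron transfer (stilbene radical-cation coupling, acetoxylation). The dione radical may also couple with itself faster than it adds to the hindered alkene.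

The fallback sets out from dione 15 and returns at 16, replacing the one-electron oxidant by a two-electron carbenoid route:
- PhI(OAc)2 and KOH in MeOH at 0 °C would convert 15 into its phenyliodonium ylide, methyl 3,5-dioxo-4-(phenyliodonio)cyclohexan-4-ide-1-carboxylate F5.
- F5 and stilbene 13 with Rh2(OAc)4 (cat.) in CH2Cl2 at 40 °C would undergo the known formal (3+2) cycloaddition of dione iodonium ylides with aryl alkenes. The zwitterion has its cation again at the carbon bearing ring M, so the same bonds form and the same trans ring closes to give 16.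

**Step 15.** Nine ether cleavages need long exposure to the Lewis acid. During it the two benzylic ring C–O bonds may ionise; the outer ring could then reclose through either oxygen flanking C3a' of ring M. HBr may also add to the activated hydroxystilbene, or the stilbene may oligomerise under acid.

The fallback sets out from aldehyde 19 and returns at 22. It moves the ether cleavage to a stage without the alkene, where ring A is deactivated by the formyl group, and ends with fluoride:
- BBr3 in CH2Cl2 (−78 → 0 °C) would give the octaphenol (2S,3S)-2-[(2S,3S)-2-(2,4-dihydroxyphenyl)-3-(3,5-dihydroxyphenyl)-4-hydroxy-2,3-dihydro-1-benzofuran-7-yl]-3-(3,5-dihydroxyphenyl)-4-hydroxy-2,3-dihydro-1-benzofuran-6-carbaldehyde F6.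
- TBSCl and imidazole in DMF would give its octakis(tert-butyldimethylsilyl) ether F7. Any ring-opened or isomeric material can be removed here by ordinary chromatography.
- Diethyl {4-[(tert-butyldimethylsilyl)oxy]benzyl}phosphonate F8 would be made from commercial diethyl (4-hydroxybenzyl)phosphonate with TBSCl and imidazole.
- Horner–Wadsworth–Emmons reaction of F7 with F8 (NaH, THF, 0 °C) would give nonakis-O-(tert-butyldimethylsilyl)gnetumontanin B F9.
- n-Bu4NF buffered with AcOH in THF at 0 °C would release 22.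

**Further compounds**

F1 | step 6 | 2-{3-bromo-2-[(2,4-dimethoxyphenyl)methoxy]-6-methoxyphenyl}-2-(3,5-dimethoxyphenyl)oxirane (racemic) | COc1ccc(COc2c(Br)ccc(OC)c2C2(c3cc(OC)cc(OC)c3)CO2)c(OC)c1
F2 | step 6 | 2-{3-bromo-2-[(2,4-dimethoxyphenyl)methoxy]-6-methoxyphenyl}-2-(3,5-dimethoxyphenyl)acetaldehyde (racemic) | COc1ccc(COc2c(Br)ccc(OC)c2C(C=O)c2cc(OC)cc(OC)c2)c(OC)c1
F3 | step 6 | 2-{3-bromo-2-[(2,4-dimethoxyphenyl)methoxy]-6-methoxyphenyl}-1-(2,4-dimethoxyphenyl)-2-(3,5-dimethoxyphenyl)ethan-1-ol (diastereomer mixture) | COc1ccc(COc2c(Br)ccc(OC)c2C(c2cc(OC)cc(OC)c2)C(O)c2ccc(OC)cc2OC)c(OC)c1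
F4 | step 6 | (2R,3R)-7-bromo-2-(2,4-dimethoxyphenyl)-3-(3,5-dimethoxyphenyl)-4-methoxy-2,3-dihydro-1-benzofuran (enantiomer of 11, formed with 11 as the racemate) | Brc1ccc(OC)c2c1O[C@@H](c1ccc(OC)cc1OC)[C@@H]2c1cc(OC)cc(OC)c1
F5 | step 10 | methyl 3,5-dioxo-4-(phenyliodonio)cyclohexan-4-ide-1-carboxylate (phenyliodonium ylide of 15) | COC(=O)C1CC(=O)[C-]([I+]c2ccccc2)C(=O)C1
F6 | step 15 | (2S,3S)-2-[(2S,3S)-2-(2,4-dihydroxyphenyl)-3-(3,5-dihydroxyphenyl)-4-hydroxy-2,3-dihydro-1-benzofuran-7-yl]-3-(3,5-dihydroxyphenyl)-4-hydroxy-2,3-dihydro-1-benzofuran-6-carbaldehyde | O=Cc1cc(O)c2c(c1)O[C@H](c1ccc(O)c3c1O[C@H](c1ccc(O)cc1O)[C@H]3c1cc(O)cc(O)c1)[C@H]2c1cc(O)cc(O)c1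
F7 | step 15 | octakis-O-(tert-butyldimethylsilyl) ether of F6 | O=Cc1cc(O[Si](C)(C)C(C)(C)C)c2c(c1)O[C@H](c1ccc(O[Si](C)(C)C(C)(C)C)c3c1O[C@H](c1ccc(O[Si](C)(C)C(C)(C)C)cc1O[Si](C)(C)C(C)(C)C)[C@H]3c1cc(O[Si](C)(C)C(C)(C)C)cc(O[Si](C)(C)C(C)(C)C)c1)[C@H]2c1cc(O[Si](C)(C)C(C)(C)C)cc(O[Si](C)(C)C(C)(C)C)c1
F8 | step 15 | diethyl {4-[(tert-butyldimethylsilyl)oxy]benzyl}phosphonate | CCOP(=O)(Cc1ccc(O[Si](C)(C)C(C)(C)C)cc1)OCC
F9 | step 15 | nonakis-O-(tert-butyldimethylsilyl)gnetumontanin B | CC(C)(C)[Si](C)(C)Oc1ccc(/C=C/c2cc(O[Si](C)(C)C(C)(C)C)c3c(c2)O[C@H](c2ccc(O[Si](C)(C)C(C)(C)C)c4c2O[C@H](c2ccc(O[Si](C)(C)C(C)(C)C)cc2O[Si](C)(C)C(C)(C)C)[C@H]4c2cc(O[Si](C)(C)C(C)(C)C)cc(O[Si](C)(C)C(C)(C)C)c2)[C@H]3c2cc(O[Si](C)(C)C(C)(C)C)cc(O[Si](C)(C)C(C)(C)C)c2)cc1
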